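1. If G is lost by a step first order in c_G and in c_L, then ln(charged c_G / present c_G) grows with the time integral of c_L, and it stops growing once c_L has gone.

| flask | G | L | remark | time |
|---|---|---|---|---|
| elm | 0.56 M | 1.2 M | run made earlier |  |
| alder | 0.88 M | 1.2 M | run made earlier |  |
| cedar | 0.40 M | 0.60 M | run made earlier |  |
| flask | 0.40 M | 1.20 M |  | 25 h |

- elm (time / h: G / %, J / %, D / %): 1.50: 47.7, 15.0, 32.0; 5.00: 28.4, 22.1, 39.0; 8.00: 21.0, 18.0, 42.4; 15.0: 19.4, 20.9, 41.3; 20.0: 20.3, 22.8, 40.5; 25.0: 18.3, 20.6, 41.8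
- alder (time / h: G / %, J / %, D / %): 2.00: 48.0, 16.0, 31.2; 3.00: 40.0, 18.4, 35.5; 6.00: 33.1, 18.9, 39.0; 10.0: 32.4, 19.7, 38.0; 15.0: 31.8, 18.9, 39.7; 25.0: 29.0, 18.1, 39.9
- cedar (time / h: G / %, J / %, D / %): 5.00: 41.3, 16.9, 34.4; 10.0: 32.0, 19.4, 36.0; 15.0: 31.6, 18.4, 39.7; 20.0: 28.9, 20.8, 38.8; 25.0: 28.5, 19.8, 39.4

(standard deviation of a reading: 1 percentage point)



1. how much G there is at 25 h, in percent of the G charged
2. how much J there is at 25 h, in percent of the G charged
3. how much D there is at 25 h, in percent of the G charged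
4. how much Z there is at 25 h, in percent of the G charged

2. The last alder reading gives 0.908 for the stall number s, that logarithm on the plateau divided by the charge ratio c_L/c_G.

3. Elm, at ratio 2.14, gives 0.793, smaller than alder, and cedar's 0.837 lies between them. The line through alder and elm has slope −0.148.

4. This flask has ratio 3.00, so my line gives s = 0.666 and G near 13.6%.

5. Leave the flask closed until 25 h: elm gave G 19.4% at 15.0 h and 18.3% at 25.0 h, so that run was flat within the scatter over those hours.

6. The forecast differs slightly from my figure, with G 12% (8% to 16%), J 21%, D 41% and Z 26%: “the reaction probably stalls because L is used up”.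

The flask gives G 12.3%, J 21.7%, D 41.3% and Z 24.7%, each inside the forecast's range.

    G + L → J + Q (k = 0.250 M⁻¹ h⁻¹)
    G + L → D + Q (k = 0.510 M⁻¹ h⁻¹)
    L + J → Z + Q (k = 0.160 M⁻¹ h⁻¹)
    L + D → Z + Q (k = 0.200 M⁻¹ h⁻¹)
    2 L → X (k = 0.350 M⁻¹ h⁻¹)

The flask's own s is 0.697. It is nearly at rest: L, the limiting reagent, fell under a fiftieth of its charge at 17.7 h and stands at 0.98% at 25.0 h. Ten times the time takes G to 11.1% and Z to 26.3%, while J stays at 21.6% and D eases to 41.0%.

For a neighbour charged with 1.6 M of G, the ratio is 0.750, and the line gives s = 0.999, so G near 47.3%. The computed flask holds G 49.7% at 25.0 h, with L at 0%.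

The runs were computed with constants of no real substance, noise included.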